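## Retrosynthetic overview

- Daucane numbering is used: C1 = methyl-bearing quaternary ring-fusion carbon, C4 = isopropyl carbinol, C5 = ring-fusion CH, C6 and C10 = acyloxy carbons, C7 = CH2, C8(Me)=C9. Late disconnections: both angelates from the triol (Yamaguchi esterification with two equivalents of angelic acid); the C4 carbinol from isopropylcerium addition to a C4 ketone; C5–H and C6–OH from syn hydroboration of a C5=C6 alkene.
- Key disconnection: the seven-membered ring (C5, C6, C7, C8, C9, C10, C1) is cut into the alkenyl carbene C6–C5=C1 (a cyclopentenyl carbene released from a 7-alkenylcycloheptatriene) and the diene C7=C8(Me)–C9=C10–OTBS. C6–C7 and C1–C10 are made in one operation by cyclopropanation and divinylcyclopropane Cope rearrangement, a formal (4+3) cycloaddition.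
- Enabling feature: in the seven-membered ring the C8=C9 bond lies 1,4 to C5–C6, so the ring with a C5=C6 bond is a cyclohepta-1,4-diene. That is the retron of a cis-divinylcyclopropane (C6, C7, C8) whose alkenyl arms are C5=C1 of the five-membered ring and C9=C10.
- Ring order: the five-membered ring is bought as a bromoenone; its carbinol stereocentre (CBS reduction) steers the key step and later becomes the C4 ketone. The seven-membered ring is formed in the key step.

Key step: step 5

## Route

Step 1
Reactants: 1 2-bromo-3-methylcyclopent-2-en-1-one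
Product: 2 (S)-2-bromo-3-methylcyclopent-2-en-1-ol
Conditions: (R)-2-methyl-CBS-oxazaborolidine (10 mol %), BH3·SMe2, THF, −20 °C; MeOH quench
Reagents that add atoms: none
Why: Corey–Bakshi–Shibata reduction, in which the bromoalkenyl side acts as the large group, should deliver hydride to one carbonyl face and set the S carbinol centre (future C4) that later directs the key step.

Step 2
Reactants: 2 (S)-2-bromo-3-methylcyclopent-2-en-1-ol
Product: 3 (S)-[(2-bromo-3-methylcyclopent-2-en-1-yl)oxy]triethylsilane
Conditions: Et3SiCl, imidazole, CH2Cl2, 0 °C to rt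
Reagents that add atoms: chlorotriethylsilane, CC[Si](Cl)(CC)CC
Why: Standard silyl ether formation gives a TES ether that is bulky enough to shield one ring face and can later be removed in the presence of TBS ethers.

Step 3
Reactants: 3 (S)-[(2-bromo-3-methylcyclopent-2-en-1-yl)oxy]triethylsilane; 4 tropylium tetrafluoroborate
Product: 6 (S)-{[2-(cyclohepta-2,4,6-trien-1-yl)-3-methylcyclopent-2-en-1-yl]oxy}triethylsilane, via alkenyllithium 5 (not isolated)
Conditions: t-BuLi (2.1 equiv), Et2O, −78 °C; then 4, THF, −78 °C to 0 °C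
Reagents that add atoms: none
Why: Bromine–lithium exchange gives alkenyllithium 5, which should add to the tropylium cation (the usual entry to 7-substituted cycloheptatrienes); the attacked tropylium carbon becomes C6.

Step 4
Reactants: 7 3-methylbut-2-enal
Product: 8 (E)-tert-butyldimethyl[(3-methylbuta-1,3-dien-1-yl)oxy]silane
Conditions: TBSOTf, Et3N, Et2O, 0 °C to rt
Reagents that add atoms: tert-butyldimethylsilyl trifluoromethanesulfonate, CC(C)(C)[Si](C)(C)OS(=O)(=O)C(F)(F)F
Why: Silyl dienol ether formation by O-silylation of the enal and γ-deprotonation should give the E-configured 1-silyloxydiene.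

Step 5
Reactants: 6 (S)-{[2-(cyclohepta-2,4,6-trien-1-yl)-3-methylcyclopent-2-en-1-yl]oxy}triethylsilane; 8 (E)-tert-butyldimethyl[(3-methylbuta-1,3-dien-1-yl)oxy]silane (3 equiv)
Product: 11 (1S,4S,10R)-10-(tert-butyldimethylsilyloxy)-4-(triethylsilyloxy)-11,12,13-trinordauca-5,8-diene, via rhodium alkenylcarbene 9 (not isolated), via cis-divinylcyclopropane 10 (not isolated)
Conditions: Rh2(O2CCF3)4 (2 mol %), 1,2-dichloroethane, 40 °C; then 80 °C
Reagents that add atoms: none
Why: Rh2(O2CCF3)4 triggers decarbenation (retro-Buchner reaction) of 6, releasing benzene and alkenylcarbene 9, which cyclopropanates the terminal C7=C8 bond of 8 (C6–C7 and C6–C8 formed) to give cis-divinylcyclopropane 10; Cope rearrangement of 10 through the boat transition state then forms C1–C10 and breaks C6–C8. The closest known reaction type is the rhodium-catalysed formal (4+3) cycloaddition of non-acceptor alkenyl carbenes from 7-alkenylcycloheptatrienes with 1,3-dienes, a case of the tandem cyclopropanation/Cope rearrangement of alkenyl carbenoids. The seven-membered ring is closed by the (3,3)-sigmatropic shift as a ring expansion of the three-membered ring, overall a (4+3) union of C6–C5–C1 with the diene termini C7 and C10. C1 and C10 are set together and stereospecifically in the boat transition state, where the ring methyl (inside position) and the E-placed OTBS group end up trans; their absolute sense follows from the cyclopropane configuration, fixed when 8 approaches the carbene carbon on the face opposite the C4 OTES group while allylic strain keeps the rhodium away from the C1 methyl. The step needs attack at the CH2=C terminus and not at the enol ether bond, a cis arrangement of the two alkenyl groups, and facial control by C4; these should come from the nucleophilic unhindered CH2 terminus of the silyloxydiene, the usual cis preference of alkenyl carbenes with dienes, and the bulky silyl ether. Warming to 80 °C is planned because the Cope step has to build the quaternary C1 with its methyl pointing inward.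

Step 6
Reactants: 11 (1S,4S,10R)-10-(tert-butyldimethylsilyloxy)-4-(triethylsilyloxy)-11,12,13-trinordauca-5,8-diene
Product: 13 (1S,4S,5S,6S,10R)-10-(tert-butyldimethylsilyloxy)-4-(triethylsilyloxy)-11,12,13-trinordauc-8-en-6-ol, via B-alkyl-9-BBN adduct 12 (not isolated)
Conditions: 9-BBN, THF, rt to 60 °C; then NaOH, H2O2, 0 °C
Reagents that add atoms: hydrogen peroxide, OO
Why: Hydroboration–oxidation should place boron on the less substituted C6 of the C5=C6 bond from the face opposite the C1 methyl and the C4 OTES group, and the syn addition sets C5–H and C6–OH cis (trans ring fusion), while the C8=C9 bond is shielded by the adjacent OTBS group and the quaternary C1.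

Step 7
Reactants: 13 (1S,4S,5S,6S,10R)-10-(tert-butyldimethylsilyloxy)-4-(triethylsilyloxy)-11,12,13-trinordauc-8-en-6-ol
Product: 14 (1S,4S,5R,6S,10R)-6,10-bis(tert-butyldimethylsilyloxy)-4-(triethylsilyloxy)-11,12,13-trinordauc-8-ene
Conditions: TBSOTf, 2,6-lutidine, CH2Cl2, −78 °C to 0 °C
Reagents that add atoms: tert-butyldimethylsilyl trifluoromethanesulfonate, CC(C)(C)[Si](C)(C)OS(=O)(=O)C(F)(F)F
Why: Silylation with a silyl triflate and a hindered base protects the C6 hydroxyl before the C4 oxidation.

Step 8
Reactants: 14 (1S,4S,5R,6S,10R)-6,10-bis(tert-butyldimethylsilyloxy)-4-(triethylsilyloxy)-11,12,13-trinordauc-8-ene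
Product: 15 (1S,4S,5R,6S,10R)-6,10-bis(tert-butyldimethylsilyloxy)-11,12,13-trinordauc-8-en-4-ol
Conditions: PPTS (cat.), MeOH/CH2Cl2, 0 °C to rt
Reagents that add atoms: none
Why: Acid-catalysed methanolysis (selective desilylation) should cleave the secondary TES ether much faster than the two more hindered TBS ethers.

Step 9
Reactants: 15 (1S,4S,5R,6S,10R)-6,10-bis(tert-butyldimethylsilyloxy)-11,12,13-trinordauc-8-en-4-ol
Product: 16 (1S,5S,6S,10R)-6,10-bis(tert-butyldimethylsilyloxy)-11,12,13-trinordauc-8-en-4-one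
Conditions: Dess–Martin periodinane, CH2Cl2, 0 °C to rt
Reagents that add atoms: none
Why: Dess–Martin oxidation under nearly neutral conditions should give the cyclopentanone without epimerising C5 or eliminating the β-silyloxy group.

Step 10
Reactants: 16 (1S,5S,6S,10R)-6,10-bis(tert-butyldimethylsilyloxy)-11,12,13-trinordauc-8-en-4-one
Product: 17 (1S,4R,5S,6S,10R)-6,10-bis(tert-butyldimethylsilyloxy)dauc-8-en-4-ol
Conditions: i-PrMgCl, anhydrous CeCl3, THF, −78 °C to −40 °C
Reagents that add atoms: isopropylmagnesium chloride, CC(C)[Mg]Cl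
Why: Organocerium 1,2-addition suppresses enolisation and reduction, and the nucleophile should approach the C4 carbonyl on the face opposite the pseudoaxial C1 methyl, placing isopropyl cis to H5 and the new hydroxyl cis to the methyl.

Step 11
Reactants: 17 (1S,4R,5S,6S,10R)-6,10-bis(tert-butyldimethylsilyloxy)dauc-8-en-4-ol
Product: 18 (1S,4R,5S,6S,10R)-dauc-8-ene-4,6,10-triol
Conditions: TBAF, THF, rt to 50 °C
Reagents that add atoms: none
Why: Fluoride-mediated desilylation removes both TBS ethers and leaves the tertiary alcohol and all stereocentres untouched.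

Step 12
Reactants: 18 (1S,4R,5S,6S,10R)-dauc-8-ene-4,6,10-triol; 19 angelic acid, (Z)-2-methylbut-2-enoic acid (two equivalents are consumed, one per ester; 4 equiv charged)
Product: 21 (1S,4R,5S,6S,10R)-6,10-bis(angeloyloxy)dauc-8-en-4-ol (CNP0183261.1), via 6-monoangelate 20 (not isolated)
Conditions: 19 (4 equiv), 2,4,6-trichlorobenzoyl chloride (4 equiv), Et3N, toluene, rt; then 18, 80 °C (no DMAP)
Reagents that add atoms: angelic acid (the second equivalent of 19, which supplies the second angeloyl group), C/C=C(/C)C(=O)O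
Why: Yamaguchi esterification through the mixed anhydride should acylate both secondary alcohols, each with one equivalent of angelic acid (the less hindered C6 hydroxyl first, then C10), and not the tertiary C4 alcohol, and the DMAP-free protocol is chosen to avoid Z to E isomerisation to the tiglate.

## Compound list

1 | 2-bromo-3-methylcyclopent-2-en-1-one | CC1=C(Br)C(=O)CC1 | starting material
2 | (S)-2-bromo-3-methylcyclopent-2-en-1-ol | O[C@H]1CCC(C)=C1Br | intermediate
3 | (S)-[(2-bromo-3-methylcyclopent-2-en-1-yl)oxy]triethylsilane | CC[Si](CC)(CC)O[C@H]1CCC(C)=C1Br | intermediate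
4 | tropylium tetrafluoroborate | [CH+]1C=CC=CC=C1.F[B-](F)(F)F | starting material
5 | (S)-[2-methyl-5-(triethylsilyloxy)cyclopent-1-en-1-yl]lithium (not isolated) | CC[Si](CC)(CC)O[C@H]1CCC(C)=C1[Li] | intermediate
6 | (S)-{[2-(cyclohepta-2,4,6-trien-1-yl)-3-methylcyclopent-2-en-1-yl]oxy}triethylsilane | CC[Si](CC)(CC)O[C@H]1CCC(C)=C1C1C=CC=CC=C1 | intermediate
7 | 3-methylbut-2-enal | CC(C)=CC=O | starting material
8 | (E)-tert-butyldimethyl[(3-methylbuta-1,3-dien-1-yl)oxy]silane | C=C(C)/C=C/O[Si](C)(C)C(C)(C)C | intermediate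
9 | rhodium alkenylcarbene from 6 on Rh2(O2CCF3)4 (not isolated; carboxylates drawn monodentate) | CC[Si](CC)(CC)O[C@H]1CCC(C)=C1C=[Rh](OC(=O)C(F)(F)F)(OC(=O)C(F)(F)F)[Rh](OC(=O)C(F)(F)F)OC(=O)C(F)(F)F | intermediate
10 | cis-divinylcyclopropane: (1S,2R)-1-methyl-1-[(E)-2-(tert-butyldimethylsilyloxy)ethenyl]-2-[(S)-2-methyl-5-(triethylsilyloxy)cyclopent-1-en-1-yl]cyclopropane (not isolated) | CC[Si](CC)(CC)O[C@H]2CCC(C)=C2[C@@H]1C[C@]1(C)/C=C/O[Si](C)(C)C(C)(C)C | intermediate
11 | (1S,4S,10R)-10-(tert-butyldimethylsilyloxy)-4-(triethylsilyloxy)-11,12,13-trinordauca-5,8-diene (C1 methyl trans to C10–O and cis to C4–O) | C1=C2[C@@H](O[Si](CC)(CC)CC)CC[C@]2(C)[C@H](O[Si](C)(C)C(C)(C)C)C=C(C)C1 | intermediate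
12 | B-alkyl-9-borabicyclo[3.3.1]nonane adduct, boron on C6 cis to H5 (not isolated) | B1(C2CCCC1CCC2)[C@H]1CC(C)=C[C@@H](O[Si](C)(C)C(C)(C)C)[C@@]2(C)CC[C@H](O[Si](CC)(CC)CC)[C@H]12 | intermediate
13 | (1S,4S,5S,6S,10R)-10-(tert-butyldimethylsilyloxy)-4-(triethylsilyloxy)-11,12,13-trinordauc-8-en-6-ol (trans-fused; 6-OH cis to H5) | O[C@H]1CC(C)=C[C@@H](O[Si](C)(C)C(C)(C)C)[C@@]2(C)CC[C@H](O[Si](CC)(CC)CC)[C@H]12 | intermediate
14 | (1S,4S,5R,6S,10R)-6,10-bis(tert-butyldimethylsilyloxy)-4-(triethylsilyloxy)-11,12,13-trinordauc-8-ene | CC(C)(C)[Si](C)(C)O[C@H]1CC(C)=C[C@@H](O[Si](C)(C)C(C)(C)C)[C@@]2(C)CC[C@H](O[Si](CC)(CC)CC)[C@H]12 | intermediate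
15 | (1S,4S,5R,6S,10R)-6,10-bis(tert-butyldimethylsilyloxy)-11,12,13-trinordauc-8-en-4-ol | CC(C)(C)[Si](C)(C)O[C@H]1CC(C)=C[C@@H](O[Si](C)(C)C(C)(C)C)[C@@]2(C)CC[C@H](O)[C@H]12 | intermediate
16 | (1S,5S,6S,10R)-6,10-bis(tert-butyldimethylsilyloxy)-11,12,13-trinordauc-8-en-4-one | CC(C)(C)[Si](C)(C)O[C@H]1CC(C)=C[C@@H](O[Si](C)(C)C(C)(C)C)[C@@]2(C)CCC(=O)[C@H]12 | intermediate
17 | (1S,4R,5S,6S,10R)-6,10-bis(tert-butyldimethylsilyloxy)dauc-8-en-4-ol | CC(C)(C)[Si](C)(C)O[C@H]1CC(C)=C[C@@H](O[Si](C)(C)C(C)(C)C)[C@@]2(C)CC[C@@](O)(C(C)C)[C@H]12 | intermediate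
18 | (1S,4R,5S,6S,10R)-dauc-8-ene-4,6,10-triol | O[C@H]1CC(C)=C[C@@H](O)[C@@]2(C)CC[C@@](O)(C(C)C)[C@H]12 | intermediate
19 | angelic acid, (Z)-2-methylbut-2-enoic acid | C/C=C(/C)C(=O)O | starting material
20 | (1S,4R,5S,6S,10R)-6-(angeloyloxy)dauc-8-ene-4,10-diol (not isolated) | C/C=C(/C)C(=O)O[C@H]1CC(C)=C[C@@H](O)[C@@]2(C)CC[C@@](O)(C(C)C)[C@H]12 | intermediate
21 | (1S,4R,5S,6S,10R)-6,10-bis(angeloyloxy)dauc-8-en-4-ol, CNP0183261.1 | C/C=C(/C)C(=O)O[C@H]1CC(C)=C[C@@H](OC(=O)/C(C)=C\C)[C@@]2(C)CC[C@@](O)(C(C)C)[C@H]12 | target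

## Step count and risks

Total step count: 12. Longest linear sequence: 11 steps (steps 1 to 3 and 5 to 12, from 1 to 21).

Steps most likely to fail:

1. Step 5 (key step). The decarbenation of the hindered alkenylcycloheptatriene may be slow and lose out to 1,5-hydrogen shifts of the triene; the cyclopropanation may also show incomplete facial or cis selectivity. Fallback, from 3 back to 11: bromine–lithium exchange of 3 and quenching with DMF would give (S)-2-methyl-5-(triethylsilyloxy)cyclopent-1-ene-1-carbaldehyde F1. Condensation with 2-(trifluoromethyl)benzenesulfonohydrazide would give the N-sulfonylhydrazone F2. Deprotonation with NaH and decomposition with AgOTf in the presence of 8 would generate the same alkenyl carbene by a diazo route at or below room temperature, so that cyclopropane 10 can be isolated and rearranged thermally in a separate operation to 11.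

2. Step 6. Hydroboration may also occur at the C8=C9 bond, and facial selectivity at C5=C6 may be incomplete, which would give the cis-fused C5/C6 epimeric pair. Fallback, from 11 back to 16, with oxygenation restricted to a conjugated double bond: methanolysis of the TES ether would give the allylic alcohol (1S,4S,10R)-10-(tert-butyldimethylsilyloxy)-11,12,13-trinordauca-5,8-dien-4-ol F3, and Dess–Martin oxidation the conjugated enone (1S,10R)-10-(tert-butyldimethylsilyloxy)-11,12,13-trinordauca-5,8-dien-4-one F4, in which only C5=C6 is conjugated with the ketone. Nucleophilic epoxidation (H2O2, NaOH, MeOH), which touches only the enone double bond and should occur anti to the C1 methyl, would give the epoxy ketone (1R,5R,6S,10R)-5,6-epoxy-10-(tert-butyldimethylsilyloxy)-11,12,13-trinordauc-8-en-4-one F5. Reductive opening at the α-carbon with SmI2 in THF/MeOH at −78 °C would give the β-hydroxy ketone (1S,5S,6S,10R)-10-(tert-butyldimethylsilyloxy)-6-hydroxy-11,12,13-trinordauc-8-en-4-one F6, and silylation with TBSOTf and 2,6-lutidine would return 16.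

3. Step 10. The branched, basic isopropyl reagent may enolise the hindered ketone, reduce it by β-hydride transfer or cause loss of the β-silyloxy group, and the facial selectivity may be incomplete. Fallback, from 16 back to 17, in two steps: addition of the smaller sp2 nucleophile isopropenylmagnesium bromide with CeCl3 would give (1S,4S,5S,6S,10R)-6,10-bis(tert-butyldimethylsilyloxy)dauca-8,11-dien-4-ol F7 (same spatial arrangement at C4 as in 17; the descriptor changes because isopropenyl outranks C5). Hydrogenation with RhCl(PPh3)3 and H2 should then reduce the 1,1-disubstituted alkene and leave the trisubstituted ring alkene, giving 17.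

## Further compounds

F1 | step 5 | (S)-2-methyl-5-(triethylsilyloxy)cyclopent-1-ene-1-carbaldehyde | CC[Si](CC)(CC)O[C@H]1CCC(C)=C1C=O
F2 | step 5 | N-sulfonylhydrazone of F1 with 2-(trifluoromethyl)benzenesulfonohydrazide | CC[Si](CC)(CC)O[C@H]1CCC(C)=C1/C=N/NS(=O)(=O)c1ccccc1C(F)(F)F
F3 | step 6 | (1S,4S,10R)-10-(tert-butyldimethylsilyloxy)-11,12,13-trinordauca-5,8-dien-4-ol | C1=C2[C@@H](O)CC[C@]2(C)[C@H](O[Si](C)(C)C(C)(C)C)C=C(C)C1
F4 | step 6 | (1S,10R)-10-(tert-butyldimethylsilyloxy)-11,12,13-trinordauca-5,8-dien-4-one | C1=C2C(=O)CC[C@]2(C)[C@H](O[Si](C)(C)C(C)(C)C)C=C(C)C1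
F5 | step 6 | (1R,5R,6S,10R)-5,6-epoxy-10-(tert-butyldimethylsilyloxy)-11,12,13-trinordauc-8-en-4-one | O3[C@H]1CC(C)=C[C@@H](O[Si](C)(C)C(C)(C)C)[C@@]2(C)CCC(=O)[C@]123
F6 | step 6 | (1S,5S,6S,10R)-10-(tert-butyldimethylsilyloxy)-6-hydroxy-11,12,13-trinordauc-8-en-4-one | O[C@H]1CC(C)=C[C@@H](O[Si](C)(C)C(C)(C)C)[C@@]2(C)CCC(=O)[C@H]12
F7 | step 10 | (1S,4S,5S,6S,10R)-6,10-bis(tert-butyldimethylsilyloxy)dauca-8,11-dien-4-ol | CC(C)(C)[Si](C)(C)O[C@H]1CC(C)=C[C@@H](O[Si](C)(C)C(C)(C)C)[C@@]2(C)CC[C@@](O)(C(C)=C)[C@H]12
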